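**Strategy.** The route rests on disconnecting the exocyclic C4a=C5 double bond, which joins the pyran ring (O2, C1, C3, C4, C4a, C8a) to ring B (C4a, C5, C6, C7, C8, C8a) and makes the core a 4-ylidene-4H-pyran. That olefin is the formal product of a pyran-4-thione carbon (C4a) and a halomethyl ketone (C5–C6). An intramolecular Eschenmoser sulfide contraction therefore forms the C4a–C5 bond, closes ring B and completes the chromophore in one operation. The precursor is a 4H-pyran-4-thione carrying the (E)-acrylate on the future C3 and, on the future C8a, the chain C8(=O)–C7(Me)(OSiEt3)–C6(=O)–C5H2Cl, with C7 taken from (S)-lactic acid.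

Key step: step 10

Remark: isochromene numbering of the target (C1, O2, C3, C4, C4a, C5 to C8, C8a) is used for all intermediates; the C5 halogen is only a leaving group, so it is carried as chloride (inert during thionation) and exchanged for iodide in the flask of step 10.

Step 1
Reactants: 1 kojic acid [5-hydroxy-2-(hydroxymethyl)-4H-pyran-4-one]
Product: 2 6-(hydroxymethyl)-4-oxo-4H-pyran-3-yl trifluoromethanesulfonate
Conditions: PhNTf2, Et3N, DMF, 0 °C → rt
Reagents that add atoms: N-phenylbis(trifluoromethanesulfonimide), O=S(=O)(N(c1ccccc1)S(=O)(=O)C(F)(F)F)C(F)(F)F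
Why: Selective O-sulfonylation (enol triflation), since only the acidic 5-hydroxyl is deprotonated by Et3N and captured by the mild triflyl donor while the primary alcohol stays free.

Step 2
Reactants: 2 6-(hydroxymethyl)-4-oxo-4H-pyran-3-yl trifluoromethanesulfonate
Product: 4 tert-butyl (E)-3-[4-oxo-5-(trifluoromethylsulfonyloxy)-4H-pyran-2-yl]acrylate, via pyranone aldehyde 3 (not isolated)
Conditions: activated MnO2, Ph3P=CHCO2tBu, CH2Cl2, rt
Reagents that add atoms: tert-butyl (triphenylphosphoranylidene)acetate, CC(C)(C)OC(=O)C=P(c1ccccc1)(c1ccccc1)c1ccccc1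
Why: Tandem MnO2 oxidation and Wittig olefination, in which the pyranyl carbinol is oxidised like an allylic alcohol and the electron-poor aldehyde is trapped at once by the stabilised ylide to give the (E)-acrylate.

Step 3
Reactants: 4 tert-butyl (E)-3-[4-oxo-5-(trifluoromethylsulfonyloxy)-4H-pyran-2-yl]acrylate
Product: 5 tert-butyl (E)-3-(5-formyl-4-oxo-4H-pyran-2-yl)acrylate
Conditions: Pd(OAc)2 (5 mol %), 1,3-bis(diphenylphosphino)propane, CO (1 atm), Et3SiH (slow addition), Et3N, DMF, 60 °C
Reagents that add atoms: carbon monoxide, [C-]#[O+]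
Why: Palladium-catalysed reductive carbonylation (formylation) of an enol triflate by oxidative addition, CO insertion and hydride transfer from the silane to the acylpalladium species, with slow silane addition to suppress direct reduction of the triflate.

Step 4
Reactants: 6 (S)-lactic acid; 7 pivalaldehyde
Product: 8 (2S,5S)-2-tert-butyl-5-methyl-1,3-dioxolan-4-one (tert-butyl and methyl cis)
Conditions: TsOH·H2O (cat.), H2SO4 (cat.), pentane, reflux, Dean–Stark; crystallisation from pentane/Et2O, −78 °C
Reagents that add atoms: none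
Why: Acid-catalysed acetalisation with azeotropic removal of water, in which C5 keeps the configuration of (S)-lactic acid and the new acetal centre C2 forms mainly as the cis isomer, which is purified by low-temperature crystallisation.

Step 5
Reactants: 8 (2S,5S)-2-tert-butyl-5-methyl-1,3-dioxolan-4-one; 5 tert-butyl (E)-3-(5-formyl-4-oxo-4H-pyran-2-yl)acrylate
Product: 11 tert-butyl (E)-3-(5-{[(2S,4R)-2-tert-butyl-4-methyl-5-oxo-1,3-dioxolan-4-yl](trimethylsilyloxy)methyl}-4-oxo-4H-pyran-2-yl)acrylate (both epimers at the silyloxy carbon), via lithium enolate 9 (not isolated), via lithium aldolate 10 (not isolated)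
Conditions: LDA, THF, −78 °C; then 5, −78 °C; then TMSCl, −78 → −20 °C
Reagents that add atoms: chlorotrimethylsilane, C[Si](C)(C)Cl
Why: Aldol addition with self-regeneration of the stereocentre, in which the planar enolate is attacked on the face opposite the tert-butyl group so that the new C7–C8 bond replaces the former C–H bond with retention (the C7 configuration of the target), while in situ O-silylation blocks retro-aldol and acetal migration and the unselectively formed carbinol centre is removed in step 7.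

Step 6
Reactants: 11 tert-butyl (E)-3-(5-{[(2S,4R)-2-tert-butyl-4-methyl-5-oxo-1,3-dioxolan-4-yl](trimethylsilyloxy)methyl}-4-oxo-4H-pyran-2-yl)acrylate; 12 chloroiodomethane
Product: 14 tert-butyl (E)-3-{5-[(2R)-4-chloro-1,2-dihydroxy-2-methyl-3-oxobutyl]-4-oxo-4H-pyran-2-yl}acrylate (both epimers at C8), via lithium hemiketal alkoxide 13 (not isolated)
Conditions: MeLi·LiBr added to 11 and ICH2Cl, THF/Et2O, −78 °C; AcOH, −78 °C; then 1 M HCl, THF, 0 °C
Reagents that add atoms: none
Why: Halomethyllithium (carbenoid) addition to a lactone carbonyl, in which chloromethyllithium generated in the presence of 11 adds to the activated acylal-type lactone, the tetrahedral alkoxide is stable at −78 °C so no second addition occurs, and aqueous acid releases pivalaldehyde and both hydroxyls; the step precedes oxidation of C8 because a C8 ketone would compete for the carbenoid.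

Step 7
Reactants: 14 tert-butyl (E)-3-{5-[(2R)-4-chloro-1,2-dihydroxy-2-methyl-3-oxobutyl]-4-oxo-4H-pyran-2-yl}acrylate
Product: 15 tert-butyl (E)-3-{5-[(2R)-4-chloro-2-hydroxy-2-methyl-3-oxobutanoyl]-4-oxo-4H-pyran-2-yl}acrylate
Conditions: Dess–Martin periodinane, CH2Cl2, 0 °C → rt
Reagents that add atoms: none
Why: Dess–Martin oxidation of the secondary pyranyl carbinol to the C8 ketone, in which both carbinol epimers converge on one compound while the tertiary C7 hydroxyl and the chloromethyl ketone are inert.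

Step 8
Reactants: 15 tert-butyl (E)-3-{5-[(2R)-4-chloro-2-hydroxy-2-methyl-3-oxobutanoyl]-4-oxo-4H-pyran-2-yl}acrylate
Product: 16 tert-butyl (E)-3-{5-[(2R)-4-chloro-2-methyl-3-oxo-2-(triethylsilyloxy)butanoyl]-4-oxo-4H-pyran-2-yl}acrylate
Conditions: TESOTf, 2,6-lutidine, CH2Cl2, −78 → 0 °C
Reagents that add atoms: triethylsilyl trifluoromethanesulfonate, CC[Si](CC)(CC)OS(=O)(=O)C(F)(F)F
Why: Silylation of a hindered tertiary alcohol with a silyl triflate and a hindered pyridine base that does not alkylate at the chloromethyl ketone.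

Step 9
Reactants: 16 tert-butyl (E)-3-{5-[(2R)-4-chloro-2-methyl-3-oxo-2-(triethylsilyloxy)butanoyl]-4-oxo-4H-pyran-2-yl}acrylate
Product: 17 tert-butyl (E)-3-{5-[(2R)-4-chloro-2-methyl-3-oxo-2-(triethylsilyloxy)butanoyl]-4-thioxo-4H-pyran-2-yl}acrylate
Conditions: Lawesson's reagent (0.55 equiv), toluene, 70 °C
Reagents that add atoms: Lawesson's reagent [2,4-bis(4-methoxyphenyl)-1,3,2,4-dithiadiphosphetane 2,4-disulfide], COc1ccc(cc1)P1(=S)SP(=S)(S1)c1ccc(OC)cc1
Why: Thionation with Lawesson's reagent, for which the 4-pyranone oxygen is the most nucleophilic and least hindered carbonyl oxygen whereas both ketones flank the quaternary C7, and in apolar toluene the chloride is too poor an electrophile for early S-alkylation.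

Step 10
Reactants: 17 tert-butyl (E)-3-{5-[(2R)-4-chloro-2-methyl-3-oxo-2-(triethylsilyloxy)butanoyl]-4-thioxo-4H-pyran-2-yl}acrylate
Product: 21 tert-butyl (E)-3-[(7S)-7-methyl-6,8-dioxo-7-(triethylsilyloxy)-7,8-dihydro-6H-isochromen-3-yl]acrylate, via iodomethyl ketone 18 (not isolated), via bridged thiopyrylium iodide 19 (not isolated), via spiro thiirane 20 (not isolated)
Conditions: NaI, MeCN, rt → 40 °C; then iPr2NEt, PPh3, rt → 60 °C
Reagents that add atoms: none
Why: Proposed new method: iodide exchange gives iodomethyl ketone 18, the thione sulfur displaces iodide (7-exo-tet) to form the bridged 4-alkylthiopyrylium salt 19, iPr2NEt removes a C5 hydrogen (acidified by the C6 ketone and the cationic sulfur), the carbanion adds to the neighbouring pyrylium carbon C4a to give thiirane 20, and PPh3 abstracts sulfur to leave C4a=C5. The closest known reaction type is the Eschenmoser sulfide contraction of thioamides and vinylogous thioesters with α-halo ketones, which has not been shown intramolecularly on a 4H-pyran-4-thione. Ring B (C4a, C5, C6, C7, C8, C8a) closes through the transannular C5–C4a bond inside the seven-membered thia-ring, a 3-exo-trig attack with respect to the thiirane and 6-exo-trig with respect to ring B, and the thia-ring then contracts by loss of sulfur. No stereocentre is created in 21, since both thiirane carbons become sp2, and C7 is untouched because it carries no hydrogen. The selectivity needed is bonding of C5 to C4a and not to the Michael position C1, which the one-atom sulfur link secures because attack at C1 would place the C4a=C8a double bond at a bridgehead of a bicyclo[3.2.1] skeleton. PPh3 is added only after S-alkylation is complete so that it meets no halomethyl ketone.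

Step 11
Reactants: 21 tert-butyl (E)-3-[(7S)-7-methyl-6,8-dioxo-7-(triethylsilyloxy)-7,8-dihydro-6H-isochromen-3-yl]acrylate
Product: 22 tert-butyl (E)-3-[(7S)-7-hydroxy-7-methyl-6,8-dioxo-7,8-dihydro-6H-isochromen-3-yl]acrylate
Conditions: HF·pyridine, THF, 0 °C
Reagents that add atoms: none
Why: Fluoride-mediated cleavage of the silyl ether under mildly acidic conditions that leave the base-sensitive bicyclic core and the tert-butyl ester intact.

Step 12
Reactants: 23 methyl orsellinate (methyl 2,4-dihydroxy-6-methylbenzoate)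
Product: 24 methyl 2,4-bis(methoxymethoxy)-6-methylbenzoate
Conditions: NaH, MOMCl, DMF, 0 °C → rt
Reagents that add atoms: chloromethyl methyl ether, COCCl
Why: Williamson-type O-alkylation of both phenoxides, the sodium salt overcoming the hydrogen bond of the ortho hydroxyl.

Step 13
Reactants: 24 methyl 2,4-bis(methoxymethoxy)-6-methylbenzoate
Product: 25 2,4-bis(methoxymethoxy)-6-methylbenzoic acid
Conditions: KOH, EtOH/H2O, reflux; then 1 M HCl to pH 4, 0 °C
Reagents that add atoms: potassium hydroxide, [K+].[OH-]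
Why: Saponification of the hindered methyl ester under forcing basic conditions to which methoxymethyl ethers are stable, followed by cold acidification mild enough to spare them.

Step 14
Reactants: 25 2,4-bis(methoxymethoxy)-6-methylbenzoic acid; 22 tert-butyl (E)-3-[(7S)-7-hydroxy-7-methyl-6,8-dioxo-7,8-dihydro-6H-isochromen-3-yl]acrylate
Product: 27 (7S)-3-[(E)-3-tert-butoxy-3-oxoprop-1-enyl]-7-methyl-6,8-dioxo-7,8-dihydro-6H-isochromen-7-yl 2,4-bis(methoxymethoxy)-6-methylbenzoate, via acid chloride 26 (not isolated)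
Conditions: 1-chloro-N,N,2-trimethylprop-1-en-1-amine, CH2Cl2, 0 °C; then 22, Et3N, DMAP, CH2Cl2, 0 °C → rt
Reagents that add atoms: none
Why: Acid chloride formation under neutral conditions with an α-chloro enamine (no HCl, so the methoxymethyl ethers survive) followed by DMAP-catalysed acylation of the tertiary C7 hydroxyl, which is flanked only by planar carbonyl carbons and whose stereocentre is not involved.

Step 15
Reactants: 27 (7S)-3-[(E)-3-tert-butoxy-3-oxoprop-1-enyl]-7-methyl-6,8-dioxo-7,8-dihydro-6H-isochromen-7-yl 2,4-bis(methoxymethoxy)-6-methylbenzoate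
Product: 28 (S)-mitorubrinic acid
Conditions: CF3CO2H/CH2Cl2 (1:3), 0 °C → rt
Reagents that add atoms: none
Why: Acidolysis in which CF3CO2H cleaves the tert-butyl ester by loss of 2-methylpropene and both methoxymethyl acetals in one operation, while C7 cannot epimerise because it bears no hydrogen.

**Compound list**

1 | kojic acid | OCC1=CC(=O)C(O)=CO1 | starting material
2 | 6-(hydroxymethyl)-4-oxo-4H-pyran-3-yl trifluoromethanesulfonate | OCC1=CC(=O)C(OS(=O)(=O)C(F)(F)F)=CO1 | intermediate
3 | 6-formyl-4-oxo-4H-pyran-3-yl trifluoromethanesulfonate | O=CC1=CC(=O)C(OS(=O)(=O)C(F)(F)F)=CO1 | intermediate (not isolated)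
4 | tert-butyl (E)-3-[4-oxo-5-(trifluoromethylsulfonyloxy)-4H-pyran-2-yl]acrylate | CC(C)(C)OC(=O)/C=C/C1=CC(=O)C(OS(=O)(=O)C(F)(F)F)=CO1 | intermediate
5 | tert-butyl (E)-3-(5-formyl-4-oxo-4H-pyran-2-yl)acrylate | CC(C)(C)OC(=O)/C=C/C1=CC(=O)C(C=O)=CO1 | intermediate
6 | (S)-lactic acid | C[C@H](O)C(=O)O | starting material
7 | pivalaldehyde | CC(C)(C)C=O | starting material
8 | (2S,5S)-2-tert-butyl-5-methyl-1,3-dioxolan-4-one | CC(C)(C)[C@H]1O[C@@H](C)C(=O)O1 | intermediate
9 | lithium (2S)-2-tert-butyl-5-methyl-1,3-dioxol-4-olate | CC(C)(C)[C@H]1OC(C)=C([O-])O1.[Li+] | intermediate (not isolated)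
10 | lithium [(2S,4R)-2-tert-butyl-4-methyl-5-oxo-1,3-dioxolan-4-yl]{6-[(E)-3-tert-butoxy-3-oxoprop-1-enyl]-4-oxo-4H-pyran-3-yl}methanolate (both carbinol epimers) | CC(C)(C)[C@H]1O[C@@](C([O-])C2=COC(/C=C/C(=O)OC(C)(C)C)=CC2=O)(C)C(=O)O1.[Li+] | intermediate (not isolated)
11 | tert-butyl (E)-3-(5-{[(2S,4R)-2-tert-butyl-4-methyl-5-oxo-1,3-dioxolan-4-yl](trimethylsilyloxy)methyl}-4-oxo-4H-pyran-2-yl)acrylate (both epimers at the silyloxy carbon) | CC(C)(C)[C@H]1O[C@@](C(O[Si](C)(C)C)C2=COC(/C=C/C(=O)OC(C)(C)C)=CC2=O)(C)C(=O)O1 | intermediate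
12 | chloroiodomethane | ClCI | starting material
13 | lithium (2S,5R)-2-tert-butyl-4-(chloromethyl)-5-methyl-5-[{6-[(E)-3-tert-butoxy-3-oxoprop-1-enyl]-4-oxo-4H-pyran-3-yl}(trimethylsilyloxy)methyl]-1,3-dioxolan-4-olate (ring configuration as in 11, C4 undefined) | CC(C)(C)[C@H]1O[C@@](C(O[Si](C)(C)C)C2=COC(/C=C/C(=O)OC(C)(C)C)=CC2=O)(C)C([O-])(CCl)O1.[Li+] | intermediate (not isolated)
14 | tert-butyl (E)-3-{5-[(2R)-4-chloro-1,2-dihydroxy-2-methyl-3-oxobutyl]-4-oxo-4H-pyran-2-yl}acrylate (both epimers at C8) | O[C@@](C(O)C1=COC(/C=C/C(=O)OC(C)(C)C)=CC1=O)(C)C(=O)CCl | intermediate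
15 | tert-butyl (E)-3-{5-[(2R)-4-chloro-2-hydroxy-2-methyl-3-oxobutanoyl]-4-oxo-4H-pyran-2-yl}acrylate | O[C@@](C(=O)C1=COC(/C=C/C(=O)OC(C)(C)C)=CC1=O)(C)C(=O)CCl | intermediate
16 | tert-butyl (E)-3-{5-[(2R)-4-chloro-2-methyl-3-oxo-2-(triethylsilyloxy)butanoyl]-4-oxo-4H-pyran-2-yl}acrylate | CC[Si](CC)(CC)O[C@@](C(=O)C1=COC(/C=C/C(=O)OC(C)(C)C)=CC1=O)(C)C(=O)CCl | intermediate
17 | tert-butyl (E)-3-{5-[(2R)-4-chloro-2-methyl-3-oxo-2-(triethylsilyloxy)butanoyl]-4-thioxo-4H-pyran-2-yl}acrylate | CC[Si](CC)(CC)O[C@@](C(=O)C1=COC(/C=C/C(=O)OC(C)(C)C)=CC1=S)(C)C(=O)CCl | intermediate (key-step precursor)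
18 | tert-butyl (E)-3-{5-[(2R)-4-iodo-2-methyl-3-oxo-2-(triethylsilyloxy)butanoyl]-4-thioxo-4H-pyran-2-yl}acrylate | CC[Si](CC)(CC)O[C@@](C(=O)C1=COC(/C=C/C(=O)OC(C)(C)C)=CC1=S)(C)C(=O)CI | intermediate (not isolated)
19 | bridged 4-alkylthiopyrylium iodide: sulfur on C4a bonded to C5H2 in a seven-membered ring (S, C5, C6, C7, C8, C8a, C4a), C7 with methyl and OSiEt3 as in 17, (E)-tert-butyl acrylate on C3 | [o+]1cc2c(SCC(=O)[C@](C)(O[Si](CC)(CC)CC)C2=O)cc1/C=C/C(=O)OC(C)(C)C.[I-] | intermediate (not isolated)
20 | spiro thiirane: sulfur bridging C4a and C5 of the 4H-pyran/ring B skeleton, C7 as in 17, thiirane carbons undefined | CC[Si](CC)(CC)O[C@@]1(C)C(=O)C2SC23C=C(/C=C/C(=O)OC(C)(C)C)OC=C3C1=O | intermediate (not isolated)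
21 | tert-butyl (E)-3-[(7S)-7-methyl-6,8-dioxo-7-(triethylsilyloxy)-7,8-dihydro-6H-isochromen-3-yl]acrylate | CC[Si](CC)(CC)O[C@@]1(C)C(=O)C=C2C=C(/C=C/C(=O)OC(C)(C)C)OC=C2C1=O | intermediate (key-step product)
22 | tert-butyl (E)-3-[(7S)-7-hydroxy-7-methyl-6,8-dioxo-7,8-dihydro-6H-isochromen-3-yl]acrylate | O[C@@]1(C)C(=O)C=C2C=C(/C=C/C(=O)OC(C)(C)C)OC=C2C1=O | intermediate
23 | methyl orsellinate (methyl 2,4-dihydroxy-6-methylbenzoate) | COC(=O)c1c(C)cc(O)cc1O | starting material
24 | methyl 2,4-bis(methoxymethoxy)-6-methylbenzoate | COCOc1cc(C)c(C(=O)OC)c(OCOC)c1 | intermediate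
25 | 2,4-bis(methoxymethoxy)-6-methylbenzoic acid | COCOc1cc(C)c(C(=O)O)c(OCOC)c1 | intermediate
26 | 2,4-bis(methoxymethoxy)-6-methylbenzoyl chloride | COCOc1cc(C)c(C(Cl)=O)c(OCOC)c1 | intermediate (not isolated)
27 | (7S)-3-[(E)-3-tert-butoxy-3-oxoprop-1-enyl]-7-methyl-6,8-dioxo-7,8-dihydro-6H-isochromen-7-yl 2,4-bis(methoxymethoxy)-6-methylbenzoate | COCOc1cc(C)c(C(=O)O[C@@]2(C)C(=O)C=C3C=C(/C=C/C(=O)OC(C)(C)C)OC=C3C2=O)c(OCOC)c1 | intermediate
28 | (S)-mitorubrinic acid, (E)-3-[(7S)-7-(2,4-dihydroxy-6-methylbenzoyloxy)-7-methyl-6,8-dioxo-7,8-dihydro-6H-isochromen-3-yl]acrylic acid | Cc1cc(O)cc(O)c1C(=O)O[C@@]1(C)C(=O)C=C2C=C(/C=C/C(=O)O)OC=C2C1=O | target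

**Step count.** Total: 15 steps. Longest linear sequence: 12 steps (kojic acid 1 to 28 through steps 1, 2, 3, 5, 6, 7, 8, 9, 10, 11, 14 and 15).

**Steps most likely to fail**

1. Step 10. S-alkylation to the strained seven-membered thia-ring may be slow, so that intermolecular alkylation or phosphine quaternisation intervenes, or the deprotonated salt may open the pyrylium ring instead of forming the thiirane. The fallback uses known chemistry, sets out from 16 and returns at 21. Reductive dechlorination (Zn, AcOH, THF, 0 °C) should give the methyl ketone tert-butyl (E)-3-{5-[(2S)-2-methyl-3-oxo-2-(triethylsilyloxy)butanoyl]-4-oxo-4H-pyran-2-yl}acrylate F1. MeOTf with 2,6-di-tert-butyl-4-methylpyridine in CH2Cl2 should then methylate the pyranone oxygen to 2-[(E)-3-tert-butoxy-3-oxoprop-1-enyl]-4-methoxy-5-[(2S)-2-methyl-3-oxo-2-(triethylsilyloxy)butanoyl]pyrylium trifluoromethanesulfonate F2. iPr2NEt in MeCN should enolise the methyl ketone, whose C5 adds ipso to the methoxy-bearing C4a with loss of methanol to give 21. This is the established condensation of 4-alkoxypyrylium salts with C–H acidic carbonyl compounds to 4-ylidene-4H-pyrans. The C4a/C1 choice is then no longer enforced by a tether, but only ipso attack is made irreversible by expulsion of methanol.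

2. Step 6. The carbenoid may add to the pyranone carbonyl or to C1 in competition with the lactone, or the tetrahedral alkoxide may break down before the quench and take up a second equivalent. The fallback sets out from 11 and returns at 14. Lactone methylenation with Cp2TiMe2 (toluene, 65 °C) should give the exocyclic enol ether tert-butyl (E)-3-(5-{[2-tert-butyl-4-methyl-5-methylidene-1,3-dioxolan-4-yl](trimethylsilyloxy)methyl}-4-oxo-4H-pyran-2-yl)acrylate F3, with ring stereocentres as in 11. N-Chlorosuccinimide in THF/H2O should chlorinate the methylene carbon, water captures the oxocarbenium ion, and dilute HCl completes loss of pivalaldehyde and of the trimethylsilyl group to give 14. Both operations are standard: titanium-mediated carbonyl methylenation of lactones, and halogenation–hydrolysis of enol ethers to α-halo ketones.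

3. Step 9. A ketone carbonyl may be thionated beside the pyranone, the phosphorus–sulfur reagent may attack the chloromethyl ketone, or the silyl ether may be lost on heating. The fallback sets out from 16 and returns at 17. O-Methylation with MeOTf (2,6-di-tert-butyl-4-methylpyridine, CH2Cl2, 0 °C) should give 2-[(E)-3-tert-butoxy-3-oxoprop-1-enyl]-5-[(2R)-4-chloro-2-methyl-3-oxo-2-(triethylsilyloxy)butanoyl]-4-methoxypyrylium trifluoromethanesulfonate F4. One equivalent of NaSH in MeCN at −40 °C should then add hydrosulfide to the methoxy-bearing carbon and expel methanol. This is the classical conversion of 4-alkoxypyrylium salts into pyran-4-thiones, run cold so that the ion-pair reaction outruns substitution at the chloromethyl ketone.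

**Further compounds**

F1 | step 10 | tert-butyl (E)-3-{5-[(2S)-2-methyl-3-oxo-2-(triethylsilyloxy)butanoyl]-4-oxo-4H-pyran-2-yl}acrylate | CC[Si](CC)(CC)O[C@@](C(=O)C1=COC(/C=C/C(=O)OC(C)(C)C)=CC1=O)(C)C(C)=O
F2 | step 10 | 2-[(E)-3-tert-butoxy-3-oxoprop-1-enyl]-4-methoxy-5-[(2S)-2-methyl-3-oxo-2-(triethylsilyloxy)butanoyl]pyrylium trifluoromethanesulfonate | [o+]1cc(C(=O)[C@](O[Si](CC)(CC)CC)(C)C(C)=O)c(OC)cc1/C=C/C(=O)OC(C)(C)C.[O-]S(=O)(=O)C(F)(F)F
F3 | step 6 | tert-butyl (E)-3-(5-{[2-tert-butyl-4-methyl-5-methylidene-1,3-dioxolan-4-yl](trimethylsilyloxy)methyl}-4-oxo-4H-pyran-2-yl)acrylate (ring stereocentres as in 11) | CC(C)(C)[C@H]1O[C@@](C(O[Si](C)(C)C)C2=COC(/C=C/C(=O)OC(C)(C)C)=CC2=O)(C)C(=C)O1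
F4 | step 9 | 2-[(E)-3-tert-butoxy-3-oxoprop-1-enyl]-5-[(2R)-4-chloro-2-methyl-3-oxo-2-(triethylsilyloxy)butanoyl]-4-methoxypyrylium trifluoromethanesulfonate | [o+]1cc(C(=O)[C@](O[Si](CC)(CC)CC)(C)C(=O)CCl)c(OC)cc1/C=C/C(=O)OC(C)(C)C.[O-]S(=O)(=O)C(F)(F)F
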